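**Plan**

1. Cuts: the lactone Cα–CH2 bond to ring A (enolate alkylation). In the ring B half, the bond from the aryl-bearing carbon to the future ketone carbon (aldol), the aryl–CH2CO bond (Pd arylation) and the succinate unit (Stobbe). In the ring A half, the C3–C3a bond of the dihydrobenzofuran, which leads back to a flavanone.
2. Enabling feature: the ring O1–C2–C3–C3a–C7a carries a carboxyl-level carbon on C3 next to aryl carbon C3a. It is therefore the contracted form of a 2-arylchroman-4-one: aryl carbon C4a (ortho to the ring oxygen) shifts from carbonyl carbon C4 to C3, and C4 leaves the ring as the ester that becomes CH2OH.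
3. Forward: chromone → (S)-flavanone → oxidative ring contraction → benzylic bromide (steps 1–8). 5-Bromovanillin → (R)-β-benzyl lactone → arylacetyl imide → aldol → protected side chain (steps 9–19). Union by enolate alkylation (step 20), then desilylation, oxidation, hydrogenolysis (steps 21–23).
4. Stereochemistry: dihydrobenzofuran C2 from the Pd/PyOx conjugate addition, C3 relayed from C2 in the ring contraction. Lactone Cβ from the Rh/Et-DuPhos hydrogenation, Cα from anti alkylation. The centre α to the ketone from the (R)-oxazolidinone boron aldol, whose carbinol centre is later oxidised away.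

Key step: step 4

Remark: the hand of the ligands in steps 3 and 11 is assigned by analogy with the facial preference reported for these catalyst classes; if the first run shows the opposite sense, the ligand antipode is used.

**Route**

Step 1
Reactants: 1 1-(2-hydroxy-3-methoxyphenyl)ethan-1-one
Product: 2 1-(5-bromo-2-hydroxy-3-methoxyphenyl)ethan-1-one
Conditions: NBS, MeCN, 0 °C → rt
Reagents that add atoms: N-bromosuccinimide, O=C1CCC(=O)N1Br
Why: Electrophilic aromatic bromination goes para to the phenol OH (C5), the only free position activated by OH and not deactivated by the acetyl group.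

Step 2
Reactants: 2 1-(5-bromo-2-hydroxy-3-methoxyphenyl)ethan-1-one
Product: 4 6-bromo-8-methoxy-4H-chromen-4-one, via enaminone 3 (not isolated)
Conditions: Me2NCH(OMe)2, toluene, 100 °C; then conc. HCl, CH2Cl2, 40 °C
Reagents that add atoms: N,N-dimethylformamide dimethyl acetal, COC(OC)N(C)C
Why: Condensation of the methyl ketone with the amide acetal gives the enaminone, and acid-promoted conjugate addition of the phenol with loss of dimethylamine closes the pyranone (enaminone chromone synthesis).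

Step 3
Reactants: 4 6-bromo-8-methoxy-4H-chromen-4-one; 5 [4-(benzyloxy)-3-methoxyphenyl]boronic acid
Product: 6 (2S)-2-[4-(benzyloxy)-3-methoxyphenyl]-6-bromo-8-methoxychroman-4-one
Conditions: Pd(OCOCF3)2 (5 mol %), (R)-t-BuPyOx (6 mol %), NH4PF6 (30 mol %), H2O (5 equiv), ClCH2CH2Cl, 60 °C
Reagents that add atoms: 5 [4-(benzyloxy)-3-methoxyphenyl]boronic acid, OB(O)c1ccc(OCc2ccccc2)c(OC)c1
Why: Asymmetric conjugate addition of the arylboronic acid to the chromone under a divalent palladium/pyridine–oxazoline catalyst (aryl-Pd insertion into C2=C3, then protonolysis of the Pd enolate) sets C2 as S by ligand control, and the aryl bromide is untouched because no zerovalent palladium is formed.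

Step 4
Reactants: 6 (2S)-2-[4-(benzyloxy)-3-methoxyphenyl]-6-bromo-8-methoxychroman-4-one
Product: 9 methyl (2S,3S)-2-[4-(benzyloxy)-3-methoxyphenyl]-5-bromo-7-methoxy-2,3-dihydro-1-benzofuran-3-carboxylate, via methyl enol ether 7 (not isolated), via trans-3-iodanyl ketal 8 (not isolated)
Conditions: PhI(OAc)2 (1.2 equiv), conc. H2SO4, HC(OMe)3, 0 °C → rt; aq. NaHCO3 work-up
Reagents that add atoms: trimethyl orthoformate, COC(OC)OC; water, O
Why: Acid and HC(OMe)3 convert the C4 ketone into methyl enol ether 7, which PhI(OAc)2 attacks at C3 anti to the equatorial C2 aryl group while methanol caps C4 to give the trans-3-(λ3-iodanyl) dimethyl ketal 8; ring A carbon C4a then shifts from C4 to C3 with loss of iodobenzene, and the dimethoxycarbenium ion ends as the methyl ester after work-up. The closest known reaction type is the oxidative ring contraction of flavanones to methyl trans-2-aryl-2,3-dihydrobenzofuran-3-carboxylates mediated by trivalent iodine or Tl(NO3)3. The ring O1–C2–C3–C3a–C7a is closed not by a cyclisation but by the 1,2-aryl shift itself, through a bridged phenonium-type transition state (aryl participation, formally 3-exo), which contracts the six-membered pyranone and expels C4 as the ester carbon. C2 is untouched and keeps the S configuration from step 3, and it fixes C3: the iodane enters trans to the aryl group, the shift inverts C3, and the ester ends trans to the aryl group (2S,3S), which is also the thermodynamically preferred arrangement. The step needs migration of C4a rather than the C2 aryl group (isoflavone pathway) and no ionisation of the benzylic C2–O1 bond; the diequatorial trans iodane places only the C4–C4a bond antiperiplanar to C3–I, the ring oxygen ortho to C4a raises its migratory aptitude, and low temperature with short acid contact protects C2.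

Step 5
Reactants: 9 methyl (2S,3S)-2-[4-(benzyloxy)-3-methoxyphenyl]-5-bromo-7-methoxy-2,3-dihydro-1-benzofuran-3-carboxylate
Product: 10 {(2S,3R)-2-[4-(benzyloxy)-3-methoxyphenyl]-5-bromo-7-methoxy-2,3-dihydro-1-benzofuran-3-yl}methanol
Conditions: LiAlH4, THF, 0 °C
Reagents that add atoms: none
Why: Hydride reduction of the methyl ester is fast at 0 °C and leaves the aryl bromide and the trans C2/C3 pair untouched (the C3 descriptor becomes R by CIP rules only).

Step 6
Reactants: 10 {(2S,3R)-2-[4-(benzyloxy)-3-methoxyphenyl]-5-bromo-7-methoxy-2,3-dihydro-1-benzofuran-3-yl}methanol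
Product: 11 (2S,3R)-2-[4-(benzyloxy)-3-methoxyphenyl]-3-[(benzyloxy)methyl]-5-bromo-7-methoxy-2,3-dihydro-1-benzofuran
Conditions: NaH, BnBr, n-Bu4NI (cat.), THF/DMF, 0 °C → rt
Reagents that add atoms: benzyl bromide, BrCc1ccccc1
Why: Williamson etherification protects the primary alcohol as a benzyl ether that falls in the final hydrogenolysis.

Step 7
Reactants: 11 (2S,3R)-2-[4-(benzyloxy)-3-methoxyphenyl]-3-[(benzyloxy)methyl]-5-bromo-7-methoxy-2,3-dihydro-1-benzofuran
Product: 14 {(2S,3R)-2-[4-(benzyloxy)-3-methoxyphenyl]-3-[(benzyloxy)methyl]-7-methoxy-2,3-dihydro-1-benzofuran-5-yl}methanol, via aryllithium 12 (not isolated), via aldehyde 13 (not isolated)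
Conditions: n-BuLi, THF, −78 °C; DMF, −78 → 0 °C; then MeOH, NaBH4, 0 °C
Reagents that add atoms: N,N-dimethylformamide, CN(C)C=O
Why: Bromine–lithium exchange outruns deprotonation at −78 °C, and formylation with DMF followed by borohydride reduction in the same flask turns the C5 bromide into the hydroxymethyl group.

Step 8
Reactants: 14 {(2S,3R)-2-[4-(benzyloxy)-3-methoxyphenyl]-3-[(benzyloxy)methyl]-7-methoxy-2,3-dihydro-1-benzofuran-5-yl}methanol
Product: 15 (2S,3R)-2-[4-(benzyloxy)-3-methoxyphenyl]-3-[(benzyloxy)methyl]-5-(bromomethyl)-7-methoxy-2,3-dihydro-1-benzofuran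
Conditions: CBr4, PPh3, CH2Cl2, 0 °C
Reagents that add atoms: carbon tetrabromide, BrC(Br)(Br)Br
Why: Appel bromination under neutral conditions gives the electron-rich benzylic bromide without acid that could ionise the C2–O bond; it is used crude at once.

Step 9
Reactants: 16 3-bromo-4-hydroxy-5-methoxybenzaldehyde
Product: 17 4-(benzyloxy)-3-bromo-5-methoxybenzaldehyde
Conditions: BnBr, K2CO3, DMF, 60 °C
Reagents that add atoms: benzyl bromide, BrCc1ccccc1
Why: Williamson etherification of the phenol.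

Step 10
Reactants: 17 4-(benzyloxy)-3-bromo-5-methoxybenzaldehyde; 18 dimethyl succinate
Product: 19 (3E)-4-[4-(benzyloxy)-3-bromo-5-methoxyphenyl]-3-(methoxycarbonyl)but-3-enoic acid
Conditions: t-BuOK, t-BuOH, reflux; aq. HCl
Reagents that add atoms: 18 dimethyl succinate, COC(=O)CCC(=O)OC
Why: Stobbe condensation (aldol, paraconic lactone, ring-opening elimination) gives the E half-ester with the free acid on the CH2 arm.

Step 11
Reactants: 19 (3E)-4-[4-(benzyloxy)-3-bromo-5-methoxyphenyl]-3-(methoxycarbonyl)but-3-enoic acid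
Product: 20 (3R)-4-[4-(benzyloxy)-3-bromo-5-methoxyphenyl]-3-(methoxycarbonyl)butanoic acid
Conditions: H2 (5 bar), [Rh(cod)((S,S)-Et-DuPhos)]OTf (1 mol %), NaOMe (10 mol %), MeOH, rt
Reagents that add atoms: none
Why: Rh/bisphospholane asymmetric hydrogenation of the itaconate-type half-ester, whose carboxylate chelates Rh beside the alkene, sets the future lactone Cβ as R; aryl bromide and benzyl ether are inert to the homogeneous catalyst.

Step 12
Reactants: 20 (3R)-4-[4-(benzyloxy)-3-bromo-5-methoxyphenyl]-3-(methoxycarbonyl)butanoic acid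
Product: 22 (4R)-4-{[4-(benzyloxy)-3-bromo-5-methoxyphenyl]methyl}oxolan-2-one, via hydroxy acid 21 (not isolated)
Conditions: KOH (1 equiv), EtOH; CaCl2, NaBH4, EtOH, −10 °C → rt; then 2 M HCl, rt
Reagents that add atoms: none
Why: Ca(BH4)2 reduces the ester but not the potassium carboxylate (chemoselective borohydride reduction), and acidification lactonises the γ-hydroxy acid with the stereocentre untouched.

Step 13
Reactants: 22 (4R)-4-{[4-(benzyloxy)-3-bromo-5-methoxyphenyl]methyl}oxolan-2-one; 23 (2-tert-butoxy-2-oxoethyl)zinc chloride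
Product: 24 tert-butyl 2-[2-(benzyloxy)-3-methoxy-5-{[(3R)-5-oxooxolan-3-yl]methyl}phenyl]acetate
Conditions: Pd(dba)2 (2 mol %), P(t-Bu)3 (2 mol %), THF, rt → 50 °C
Reagents that add atoms: 23 (2-tert-butoxy-2-oxoethyl)zinc chloride, CC(C)(C)OC(=O)C[Zn]Cl
Why: Pd-catalysed α-arylation of the zinc ester enolate (Reformatsky-type Negishi coupling) replaces the aryl bromide by CH2CO2t-Bu under conditions too mild to enolise the lactone.

Step 14
Reactants: 24 tert-butyl 2-[2-(benzyloxy)-3-methoxy-5-{[(3R)-5-oxooxolan-3-yl]methyl}phenyl]acetate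
Product: 25 2-[2-(benzyloxy)-3-methoxy-5-{[(3R)-5-oxooxolan-3-yl]methyl}phenyl]acetic acid
Conditions: CF3CO2H/CH2Cl2 (1:4), 0 °C → rt
Reagents that add atoms: none
Why: Acidolysis of the tert-butyl ester (loss of isobutene) frees the arylacetic acid; lactone and aryl benzyl ether survive short exposure at or below room temperature.

Step 15
Reactants: 25 2-[2-(benzyloxy)-3-methoxy-5-{[(3R)-5-oxooxolan-3-yl]methyl}phenyl]acetic acid; 26 (4R)-4-benzyl-1,3-oxazolidin-2-one
Product: 28 (4R)-4-benzyl-3-{[2-(benzyloxy)-3-methoxy-5-{[(3R)-5-oxooxolan-3-yl]methyl}phenyl]acetyl}-1,3-oxazolidin-2-one, via mixed pivalic anhydride 27 (not isolated)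
Conditions: t-BuCOCl, Et3N, THF, −20 °C; then 26, LiCl, −20 °C → rt
Reagents that add atoms: 26 (4R)-4-benzyl-1,3-oxazolidin-2-one, O=C1N[C@H](Cc2ccccc2)CO1
Why: N-Acylation of the oxazolidinone by the mixed anhydride with Et3N/LiCl avoids strong base, so the lactone is not enolised.

Step 16
Reactants: 28 (4R)-4-benzyl-3-{[2-(benzyloxy)-3-methoxy-5-{[(3R)-5-oxooxolan-3-yl]methyl}phenyl]acetyl}-1,3-oxazolidin-2-one; 29 4-(benzyloxy)-3-methoxybenzaldehyde
Product: 31 (4R)-4-benzyl-3-{(2R,3R)-2-[2-(benzyloxy)-3-methoxy-5-{[(3R)-5-oxooxolan-3-yl]methyl}phenyl]-3-[4-(benzyloxy)-3-methoxyphenyl]-3-hydroxypropanoyl}-1,3-oxazolidin-2-one, via Z boron enolate 30 (not isolated)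
Conditions: n-Bu2BOTf, i-Pr2NEt, CH2Cl2, −78 → 0 °C; 29, −78 → 0 °C; pH 7 buffer, MeOH, 30% H2O2, 0 °C
Reagents that add atoms: 29 4-(benzyloxy)-3-methoxybenzaldehyde, O=Cc1ccc(OCc2ccccc2)c(OC)c1
Why: Evans syn aldol: the Z dibutylboron enolate reacts through a closed Zimmerman–Traxler chair on the face away from the auxiliary benzyl group, setting the aryl-bearing carbon as 2R (the centre that survives) and the carbinol as 3R, while the lactone is not enolised by Bu2BOTf/amine.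

Step 17
Reactants: 31 (4R)-4-benzyl-3-{(2R,3R)-2-[2-(benzyloxy)-3-methoxy-5-{[(3R)-5-oxooxolan-3-yl]methyl}phenyl]-3-[4-(benzyloxy)-3-methoxyphenyl]-3-hydroxypropanoyl}-1,3-oxazolidin-2-one
Product: 32 (4R)-4-benzyl-3-{(2R,3R)-2-[2-(benzyloxy)-3-methoxy-5-{[(3R)-5-oxooxolan-3-yl]methyl}phenyl]-3-[4-(benzyloxy)-3-methoxyphenyl]-3-[(tert-butyldimethylsilyl)oxy]propanoyl}-1,3-oxazolidin-2-one
Conditions: t-BuMe2SiOTf, 2,6-lutidine, CH2Cl2, −78 → 0 °C
Reagents that add atoms: tert-butyldimethylsilyl triflate, CC(C)(C)[Si](C)(C)OS(=O)(=O)C(F)(F)F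
Why: Silylation of the hindered benzylic alcohol with the silyl triflate blocks retro-aldol cleavage and marks this oxygen for the later oxidation.

Step 18
Reactants: 32 (4R)-4-benzyl-3-{(2R,3R)-2-[2-(benzyloxy)-3-methoxy-5-{[(3R)-5-oxooxolan-3-yl]methyl}phenyl]-3-[4-(benzyloxy)-3-methoxyphenyl]-3-[(tert-butyldimethylsilyl)oxy]propanoyl}-1,3-oxazolidin-2-one
Product: 33 (4R)-4-{[4-(benzyloxy)-3-{(1R,2S)-1-[4-(benzyloxy)-3-methoxyphenyl]-1-[(tert-butyldimethylsilyl)oxy]-3-hydroxypropan-2-yl}-5-methoxyphenyl]methyl}oxolan-2-one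
Conditions: NaBH4, THF/H2O (4:1), 0 °C → rt
Reagents that add atoms: none
Why: Borohydride reduction of the activated N-acyl oxazolidinone in wet THF gives the primary alcohol and releases the auxiliary, while the less electrophilic γ-lactone reacts far more slowly (the aryl-bearing carbon becomes S by CIP rules only).

Step 19
Reactants: 33 (4R)-4-{[4-(benzyloxy)-3-{(1R,2S)-1-[4-(benzyloxy)-3-methoxyphenyl]-1-[(tert-butyldimethylsilyl)oxy]-3-hydroxypropan-2-yl}-5-methoxyphenyl]methyl}oxolan-2-one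
Product: 34 (4R)-4-{[4-(benzyloxy)-3-{(1R,2S)-3-(benzyloxy)-1-[4-(benzyloxy)-3-methoxyphenyl]-1-[(tert-butyldimethylsilyl)oxy]propan-2-yl}-5-methoxyphenyl]methyl}oxolan-2-one
Conditions: 2-benzyloxy-1-methylpyridinium triflate, MgO, PhCF3, 83 °C
Reagents that add atoms: 2-benzyloxy-1-methylpyridinium triflate, C[n+]1ccccc1OCc1ccccc1.[O-]S(=O)(=O)C(F)(F)F
Why: Benzyl transfer from the N-methylpyridinium salt (thermal SN1-type O-benzylation buffered by MgO) etherifies the primary alcohol under neutral conditions, so neither silyl migration nor lactone opening by an alkoxide can occur.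

Step 20
Reactants: 34 (4R)-4-{[4-(benzyloxy)-3-{(1R,2S)-3-(benzyloxy)-1-[4-(benzyloxy)-3-methoxyphenyl]-1-[(tert-butyldimethylsilyl)oxy]propan-2-yl}-5-methoxyphenyl]methyl}oxolan-2-one; 15 (2S,3R)-2-[4-(benzyloxy)-3-methoxyphenyl]-3-[(benzyloxy)methyl]-5-(bromomethyl)-7-methoxy-2,3-dihydro-1-benzofuran
Product: 36 (3R,4R)-3-({(2S,3R)-2-[4-(benzyloxy)-3-methoxyphenyl]-3-[(benzyloxy)methyl]-7-methoxy-2,3-dihydro-1-benzofuran-5-yl}methyl)-4-{[4-(benzyloxy)-3-{(1R,2S)-3-(benzyloxy)-1-[4-(benzyloxy)-3-methoxyphenyl]-1-[(tert-butyldimethylsilyl)oxy]propan-2-yl}-5-methoxyphenyl]methyl}oxolan-2-one, via lithium enolate 35 (not isolated)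
Conditions: LiN(SiMe3)2, THF, −78 °C; then 15, DMPU, −78 → −40 °C
Reagents that add atoms: 15 (2S,3R)-2-[4-(benzyloxy)-3-methoxyphenyl]-3-[(benzyloxy)methyl]-5-(bromomethyl)-7-methoxy-2,3-dihydro-1-benzofuran, BrCc1cc(OC)c2c(c1)[C@H](COCc1ccccc1)[C@@H](c1ccc(OCc3ccccc3)c(OC)c1)O2
Why: Alkylation of the lactone lithium enolate by the benzylic bromide occurs anti to the Cβ substituent and gives the trans-α,β-dibenzyl lactone (3R,4R), the standard entry to dibenzylbutyrolactone lignans.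

Step 21
Reactants: 36 the silyl ether from step 20
Product: 37 (3R,4R)-3-({(2S,3R)-2-[4-(benzyloxy)-3-methoxyphenyl]-3-[(benzyloxy)methyl]-7-methoxy-2,3-dihydro-1-benzofuran-5-yl}methyl)-4-{[4-(benzyloxy)-3-{(1R,2S)-3-(benzyloxy)-1-[4-(benzyloxy)-3-methoxyphenyl]-1-hydroxypropan-2-yl}-5-methoxyphenyl]methyl}oxolan-2-one
Conditions: HF·pyridine, pyridine, THF, 0 °C → rt
Reagents that add atoms: none
Why: Fluoride desilylation frees the benzylic secondary alcohol, and the buffered reagent leaves lactone, benzyl ethers and the benzylic C–O bonds intact.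

Step 22
Reactants: 37 the secondary alcohol from step 21
Product: 38 (3R,4R)-3-({(2S,3R)-2-[4-(benzyloxy)-3-methoxyphenyl]-3-[(benzyloxy)methyl]-7-methoxy-2,3-dihydro-1-benzofuran-5-yl}methyl)-4-{[4-(benzyloxy)-3-{(2S)-3-(benzyloxy)-1-[4-(benzyloxy)-3-methoxyphenyl]-1-oxopropan-2-yl}-5-methoxyphenyl]methyl}oxolan-2-one
Conditions: Dess–Martin periodinane, pyridine, CH2Cl2, 0 °C → rt
Reagents that add atoms: none
Why: Dess–Martin oxidation under buffered, non-basic conditions gives the aryl ketone without enolising the new α-aryl ketone, so the adjacent S centre is kept.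

Step 23
Reactants: 38 the penta-benzyl ketone from step 22
Product: 39 CNP0111438.1, (3R,4R)-4-{[4-hydroxy-3-{(2S)-3-hydroxy-1-(4-hydroxy-3-methoxyphenyl)-1-oxopropan-2-yl}-5-methoxyphenyl]methyl}-3-({(2S,3R)-2-(4-hydroxy-3-methoxyphenyl)-3-(hydroxymethyl)-7-methoxy-2,3-dihydro-1-benzofuran-5-yl}methyl)oxolan-2-one
Conditions: H2 (1 atm), 10% Pd/C, EtOAc/MeOH, rt
Reagents that add atoms: none
Why: Hydrogenolysis of the three aryl and two alkyl benzyl ethers under neutral conditions frees all hydroxyl groups without exposing the base- and acid-labile α-aryl-β-hydroxy ketone, and the electron-rich aryl ketone, lactone and dihydrobenzofuran should resist 1 atm H2.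

**Compound list**

1 | 1-(2-hydroxy-3-methoxyphenyl)ethan-1-one | CC(=O)c1cccc(OC)c1O | starting material
2 | 1-(5-bromo-2-hydroxy-3-methoxyphenyl)ethan-1-one | CC(=O)c1cc(Br)cc(OC)c1O | intermediate
3 | (E)-1-(5-bromo-2-hydroxy-3-methoxyphenyl)-3-(dimethylamino)prop-2-en-1-one | CN(C)/C=C/C(=O)c1cc(Br)cc(OC)c1O | intermediate
4 | 6-bromo-8-methoxy-4H-chromen-4-one | O=c1ccoc2c(OC)cc(Br)cc12 | intermediate
5 | [4-(benzyloxy)-3-methoxyphenyl]boronic acid | OB(O)c1ccc(OCc2ccccc2)c(OC)c1 | starting material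
6 | (2S)-2-[4-(benzyloxy)-3-methoxyphenyl]-6-bromo-8-methoxychroman-4-one | O=C1C[C@@H](c2ccc(OCc3ccccc3)c(OC)c2)Oc2c(OC)cc(Br)cc12 | intermediate
7 | (2S)-2-[4-(benzyloxy)-3-methoxyphenyl]-6-bromo-4,8-dimethoxy-2H-chromene | COC1=C[C@@H](c2ccc(OCc3ccccc3)c(OC)c2)Oc2c(OC)cc(Br)cc12 | intermediate
8 | (2R,3R)-3-[acetoxy(phenyl)-λ3-iodanyl]-2-[4-(benzyloxy)-3-methoxyphenyl]-6-bromo-4,4,8-trimethoxychromane (2,3-trans) | COC1(OC)[C@H](I(OC(C)=O)c2ccccc2)[C@@H](c2ccc(OCc3ccccc3)c(OC)c2)Oc2c(OC)cc(Br)cc12 | intermediate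
9 | methyl (2S,3S)-2-[4-(benzyloxy)-3-methoxyphenyl]-5-bromo-7-methoxy-2,3-dihydro-1-benzofuran-3-carboxylate | Brc1cc(OC)c2c(c1)[C@H](C(=O)OC)[C@@H](c1ccc(OCc3ccccc3)c(OC)c1)O2 | intermediate
10 | {(2S,3R)-2-[4-(benzyloxy)-3-methoxyphenyl]-5-bromo-7-methoxy-2,3-dihydro-1-benzofuran-3-yl}methanol | Brc1cc(OC)c2c(c1)[C@H](CO)[C@@H](c1ccc(OCc3ccccc3)c(OC)c1)O2 | intermediate
11 | (2S,3R)-2-[4-(benzyloxy)-3-methoxyphenyl]-3-[(benzyloxy)methyl]-5-bromo-7-methoxy-2,3-dihydro-1-benzofuran | Brc1cc(OC)c2c(c1)[C@H](COCc1ccccc1)[C@@H](c1ccc(OCc3ccccc3)c(OC)c1)O2 | intermediate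
12 | 5-lithio derivative of 11 | [Li]c1cc(OC)c2c(c1)[C@H](COCc1ccccc1)[C@@H](c1ccc(OCc3ccccc3)c(OC)c1)O2 | intermediate
13 | (2S,3R)-2-[4-(benzyloxy)-3-methoxyphenyl]-3-[(benzyloxy)methyl]-7-methoxy-2,3-dihydro-1-benzofuran-5-carbaldehyde | O=Cc1cc(OC)c2c(c1)[C@H](COCc1ccccc1)[C@@H](c1ccc(OCc3ccccc3)c(OC)c1)O2 | intermediate
14 | {(2S,3R)-2-[4-(benzyloxy)-3-methoxyphenyl]-3-[(benzyloxy)methyl]-7-methoxy-2,3-dihydro-1-benzofuran-5-yl}methanol | OCc1cc(OC)c2c(c1)[C@H](COCc1ccccc1)[C@@H](c1ccc(OCc3ccccc3)c(OC)c1)O2 | intermediate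
15 | (2S,3R)-2-[4-(benzyloxy)-3-methoxyphenyl]-3-[(benzyloxy)methyl]-5-(bromomethyl)-7-methoxy-2,3-dihydro-1-benzofuran | BrCc1cc(OC)c2c(c1)[C@H](COCc1ccccc1)[C@@H](c1ccc(OCc3ccccc3)c(OC)c1)O2 | intermediate
16 | 3-bromo-4-hydroxy-5-methoxybenzaldehyde (5-bromovanillin) | O=Cc1cc(Br)c(O)c(OC)c1 | starting material
17 | 4-(benzyloxy)-3-bromo-5-methoxybenzaldehyde | O=Cc1cc(Br)c(OCc2ccccc2)c(OC)c1 | intermediate
18 | dimethyl succinate | COC(=O)CCC(=O)OC | starting material
19 | (3E)-4-[4-(benzyloxy)-3-bromo-5-methoxyphenyl]-3-(methoxycarbonyl)but-3-enoic acid | COC(=O)/C(=C/c1cc(Br)c(OCc2ccccc2)c(OC)c1)CC(=O)O | intermediate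
20 | (3R)-4-[4-(benzyloxy)-3-bromo-5-methoxyphenyl]-3-(methoxycarbonyl)butanoic acid | COC(=O)[C@H](Cc1cc(Br)c(OCc2ccccc2)c(OC)c1)CC(=O)O | intermediate
21 | (3R)-4-[4-(benzyloxy)-3-bromo-5-methoxyphenyl]-3-(hydroxymethyl)butanoic acid | OC[C@H](Cc1cc(Br)c(OCc2ccccc2)c(OC)c1)CC(=O)O | intermediate
22 | (4R)-4-{[4-(benzyloxy)-3-bromo-5-methoxyphenyl]methyl}oxolan-2-one | Brc1cc(C[C@H]2COC(=O)C2)cc(OC)c1OCc1ccccc1 | intermediate
23 | (2-tert-butoxy-2-oxoethyl)zinc chloride | CC(C)(C)OC(=O)C[Zn]Cl | starting material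
24 | tert-butyl 2-[2-(benzyloxy)-3-methoxy-5-{[(3R)-5-oxooxolan-3-yl]methyl}phenyl]acetate | CC(C)(C)OC(=O)Cc1cc(C[C@H]2COC(=O)C2)cc(OC)c1OCc1ccccc1 | intermediate
25 | 2-[2-(benzyloxy)-3-methoxy-5-{[(3R)-5-oxooxolan-3-yl]methyl}phenyl]acetic acid | OC(=O)Cc1cc(C[C@H]2COC(=O)C2)cc(OC)c1OCc1ccccc1 | intermediate
26 | (4R)-4-benzyl-1,3-oxazolidin-2-one | O=C1N[C@H](Cc2ccccc2)CO1 | starting material
27 | mixed anhydride of 25 with pivalic acid | CC(C)(C)C(=O)OC(=O)Cc1cc(C[C@H]2COC(=O)C2)cc(OC)c1OCc1ccccc1 | intermediate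
28 | (4R)-4-benzyl-3-{[2-(benzyloxy)-3-methoxy-5-{[(3R)-5-oxooxolan-3-yl]methyl}phenyl]acetyl}-1,3-oxazolidin-2-one | O=C(Cc1cc(C[C@H]2COC(=O)C2)cc(OC)c1OCc1ccccc1)N1[C@H](Cc2ccccc2)COC1=O | intermediate
29 | 4-(benzyloxy)-3-methoxybenzaldehyde | O=Cc1ccc(OCc2ccccc2)c(OC)c1 | starting material
30 | Z dibutylboron enolate of 28 | CCCCB(CCCC)O/C(=C\c1cc(C[C@H]2COC(=O)C2)cc(OC)c1OCc1ccccc1)N1[C@H](Cc2ccccc2)COC1=O | intermediate
31 | (4R)-4-benzyl-3-{(2R,3R)-2-[2-(benzyloxy)-3-methoxy-5-{[(3R)-5-oxooxolan-3-yl]methyl}phenyl]-3-[4-(benzyloxy)-3-methoxyphenyl]-3-hydroxypropanoyl}-1,3-oxazolidin-2-one | O=C([C@H](c1cc(C[C@H]2COC(=O)C2)cc(OC)c1OCc1ccccc1)[C@@H](O)c1ccc(OCc2ccccc2)c(OC)c1)N1[C@H](Cc2ccccc2)COC1=O | intermediate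
32 | (4R)-4-benzyl-3-{(2R,3R)-2-[2-(benzyloxy)-3-methoxy-5-{[(3R)-5-oxooxolan-3-yl]methyl}phenyl]-3-[4-(benzyloxy)-3-methoxyphenyl]-3-[(tert-butyldimethylsilyl)oxy]propanoyl}-1,3-oxazolidin-2-one | O=C([C@H](c1cc(C[C@H]2COC(=O)C2)cc(OC)c1OCc1ccccc1)[C@@H](O[Si](C)(C)C(C)(C)C)c1ccc(OCc2ccccc2)c(OC)c1)N1[C@H](Cc2ccccc2)COC1=O | intermediate
33 | (4R)-4-{[4-(benzyloxy)-3-{(1R,2S)-1-[4-(benzyloxy)-3-methoxyphenyl]-1-[(tert-butyldimethylsilyl)oxy]-3-hydroxypropan-2-yl}-5-methoxyphenyl]methyl}oxolan-2-one | OC[C@H](c1cc(C[C@H]2COC(=O)C2)cc(OC)c1OCc1ccccc1)[C@@H](O[Si](C)(C)C(C)(C)C)c1ccc(OCc2ccccc2)c(OC)c1 | intermediate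
34 | (4R)-4-{[4-(benzyloxy)-3-{(1R,2S)-3-(benzyloxy)-1-[4-(benzyloxy)-3-methoxyphenyl]-1-[(tert-butyldimethylsilyl)oxy]propan-2-yl}-5-methoxyphenyl]methyl}oxolan-2-one | c1ccccc1COC[C@H](c1cc(C[C@H]2COC(=O)C2)cc(OC)c1OCc1ccccc1)[C@@H](O[Si](C)(C)C(C)(C)C)c1ccc(OCc2ccccc2)c(OC)c1 | intermediate
35 | lithium enolate of 34 | c1ccccc1COC[C@H](c1cc(C[C@H]2COC(O[Li])=C2)cc(OC)c1OCc1ccccc1)[C@@H](O[Si](C)(C)C(C)(C)C)c1ccc(OCc2ccccc2)c(OC)c1 | intermediate
36 | (3R,4R)-3-({(2S,3R)-2-[4-(benzyloxy)-3-methoxyphenyl]-3-[(benzyloxy)methyl]-7-methoxy-2,3-dihydro-1-benzofuran-5-yl}methyl)-4-{[4-(benzyloxy)-3-{(1R,2S)-3-(benzyloxy)-1-[4-(benzyloxy)-3-methoxyphenyl]-1-[(tert-butyldimethylsilyl)oxy]propan-2-yl}-5-methoxyphenyl]methyl}oxolan-2-one | COc1cc([C@H](O[Si](C)(C)C(C)(C)C)[C@H](COCc2ccccc2)c2cc(C[C@H]3COC(=O)[C@@H]3Cc3cc(OC)c4c(c3)[C@H](COCc3ccccc3)[C@@H](c3ccc(OCc5ccccc5)c(OC)c3)O4)cc(OC)c2OCc2ccccc2)ccc1OCc1ccccc1 | intermediate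
37 | (3R,4R)-3-({(2S,3R)-2-[4-(benzyloxy)-3-methoxyphenyl]-3-[(benzyloxy)methyl]-7-methoxy-2,3-dihydro-1-benzofuran-5-yl}methyl)-4-{[4-(benzyloxy)-3-{(1R,2S)-3-(benzyloxy)-1-[4-(benzyloxy)-3-methoxyphenyl]-1-hydroxypropan-2-yl}-5-methoxyphenyl]methyl}oxolan-2-one | COc1cc([C@H](O)[C@H](COCc2ccccc2)c2cc(C[C@H]3COC(=O)[C@@H]3Cc3cc(OC)c4c(c3)[C@H](COCc3ccccc3)[C@@H](c3ccc(OCc5ccccc5)c(OC)c3)O4)cc(OC)c2OCc2ccccc2)ccc1OCc1ccccc1 | intermediate
38 | (3R,4R)-3-({(2S,3R)-2-[4-(benzyloxy)-3-methoxyphenyl]-3-[(benzyloxy)methyl]-7-methoxy-2,3-dihydro-1-benzofuran-5-yl}methyl)-4-{[4-(benzyloxy)-3-{(2S)-3-(benzyloxy)-1-[4-(benzyloxy)-3-methoxyphenyl]-1-oxopropan-2-yl}-5-methoxyphenyl]methyl}oxolan-2-one | COc1cc(C(=O)[C@H](COCc2ccccc2)c2cc(C[C@H]3COC(=O)[C@@H]3Cc3cc(OC)c4c(c3)[C@H](COCc3ccccc3)[C@@H](c3ccc(OCc5ccccc5)c(OC)c3)O4)cc(OC)c2OCc2ccccc2)ccc1OCc1ccccc1 | intermediate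
39 | CNP0111438.1, (3R,4R)-4-{[4-hydroxy-3-{(2S)-3-hydroxy-1-(4-hydroxy-3-methoxyphenyl)-1-oxopropan-2-yl}-5-methoxyphenyl]methyl}-3-({(2S,3R)-2-(4-hydroxy-3-methoxyphenyl)-3-(hydroxymethyl)-7-methoxy-2,3-dihydro-1-benzofuran-5-yl}methyl)oxolan-2-one | COc1cc(C(=O)[C@H](CO)c2cc(C[C@H]3COC(=O)[C@@H]3Cc3cc(OC)c4c(c3)[C@H](CO)[C@@H](c3ccc(O)c(OC)c3)O4)cc(OC)c2O)ccc1O | target

**Step count and risks**

Total: 23 steps. Longest linear sequence: 15 steps (steps 9–23, from 5-bromovanillin 16); the ring A branch (steps 1–8) joins at step 20.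

Steps most likely to fail:

Step 4. The C2 aryl group may migrate instead of C4a, or C3 may simply be methoxylated, and acid-induced ionisation of the benzylic C2–O bond may erode enantiopurity. Fallback by photochemical Wolff ring contraction, setting out from 6: LiN(SiMe3)2 and CF3CO2CH2CF3 at −78 °C give the 3-trifluoroacetyl flavanone F1, which MsN3/Et3N converts in the same flask into the 3-diazo flavanone F2. Irradiation in MeOH (Pyrex filter) causes loss of N2, shift of C4a to the carbene carbon and addition of methanol to the ketene; the ester is expected as a mixture of 9 and its cis C3 epimer F3. DBU equilibrates F3 to the trans ester, and the route is rejoined at 9.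

Step 18. Hydride attack on the hindered imide may be slow enough that reductive opening of the γ-lactone competes. Fallback setting out from 32: LiOH/H2O2 (THF/H2O, 0 °C) removes the auxiliary, and acidification recloses any opened lactone to give the carboxylic acid F4. BH3·SMe2 (THF, 0 °C) then reduces the acid in preference to the lactone and returns to 33.

Step 23. The two alkyl benzyl ethers may cleave slowly, so that over-reduction of the aryl ketone or hydrogenolysis of the benzylic C2–O bond of the dihydrobenzofuran sets in. Fallback setting out from 38: Lewis-acid debenzylation with BCl3 and pentamethylbenzene as cation scavenger (CH2Cl2, −78 °C) replaces hydrogenolysis and gives 39 directly; this fallback makes no new compound (F0).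

Further compounds
F1 | step 4 | (2S)-2-[4-(benzyloxy)-3-methoxyphenyl]-6-bromo-8-methoxy-3-(trifluoroacetyl)chroman-4-one (C3 not defined) | O=C1C(C(=O)C(F)(F)F)[C@@H](c2ccc(OCc3ccccc3)c(OC)c2)Oc2c(OC)cc(Br)cc12
F2 | step 4 | (2R)-2-[4-(benzyloxy)-3-methoxyphenyl]-6-bromo-3-diazo-8-methoxychroman-4-one (same spatial arrangement at C2 as 6) | O=C1C(=[N+]=[N-])[C@@H](c2ccc(OCc3ccccc3)c(OC)c2)Oc2c(OC)cc(Br)cc12
F3 | step 4 | methyl (2S,3R)-2-[4-(benzyloxy)-3-methoxyphenyl]-5-bromo-7-methoxy-2,3-dihydro-1-benzofuran-3-carboxylate (cis) | Brc1cc(OC)c2c(c1)[C@@H](C(=O)OC)[C@@H](c1ccc(OCc3ccccc3)c(OC)c1)O2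
F4 | step 18 | (2R,3R)-2-[2-(benzyloxy)-3-methoxy-5-{[(3R)-5-oxooxolan-3-yl]methyl}phenyl]-3-[4-(benzyloxy)-3-methoxyphenyl]-3-[(tert-butyldimethylsilyl)oxy]propanoic acid | OC(=O)[C@H](c1cc(C[C@H]2COC(=O)C2)cc(OC)c1OCc1ccccc1)[C@@H](O[Si](C)(C)C(C)(C)C)c1ccc(OCc2ccccc2)c(OC)c1
F0 | step 23 | none | none
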